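A direct plan would make ring A as the silyl-protected prenylated 2′-hydroxyacetophenone A1 and join it by aldol condensation to the catechol aldehyde A2, which carries the open (3E)-3,7-dimethylocta-3,6-dienyl chain. It would close ring C of chalcone A3 by an enantioselective oxa-Michael addition to A4 and close the chroman last by an oxidative palladium cyclisation.
Its three weakest operations would be the following.
(a) The thermal O-to-C transfer of the prenyl group (para-Claisen–Cope near 200 °C) that has to place the side chain at C6. It runs on aryl silyl ethers, can stop at the reverse-prenyl dienone, cyclise to a dimethylchroman or leak to C8, and it needs three protecting-group steps around it.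
(b) The phenoxide ring closure of the chalcone that sets C2. The addition is reversible, the 2′,6′-dioxygenated chalcone is a twisted, poor acceptor, and every later basic step can reopen ring C by the retro-Michael path and erase the centre.
(c) The last ring closure, which must create the quaternary C–O centre, steer β-hydride elimination to the (E)-diene and spare a free catechol beside a quinone oxidant. Its configuration would rest on an untested catalyst–substrate match, tried on the most precious intermediate.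

**Plan of the new route**

Cuts: (1) the C2–C1′ bond between ring C and ring B, made by an enantioselective rhodium-catalysed 1,4-addition of chromanylboronic acid 25 to chromone 10; (2) ring A of 10 at C8–C8a, C5–C6, C7–C8 and C4a–C5, i.e. ring A is built around the prenyl group by a Danheiser benzannulation of the γ-pyrone diazo ketone 3 with the prenyl siloxyalkyne 6; (3) in 25, the O1–C2 bond of the chroman (epoxide opening) and the C1′=C2′ bond of the diene (olefination).
Feature used by the key step: ring A is a benzo ring fused to the pyranone across C4a–C8a, with oxygens at C5 and C7 flanking the prenyl-bearing C6 and with C8 unsubstituted. A ketene carbon (C5–O), the two carbons of an ynol ether (C6 with its substituent, C7–O), a ketene CH (C8) and the C8a=C4a unit of a γ-pyrone give exactly this pattern, so the prenyl group can only end at C6 and the free hydroxyl only at C5.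
Order of rings: ring C is bought as a γ-pyrone, ring A is fused onto it (step 3), ring D is closed on the separate ring B fragment (step 9), and C2 is created last, when the halves are joined (step 13).
The weak steps do not arise. There is no prenyl migration, because the position follows from the ring construction. There is no chalcone and no phenoxide addition at C2, because the centre is set by C–C bond formation on a chromone under catalyst control. There is no oxidative ring closure on late material, because the quaternary centre comes from a reagent-controlled epoxidation and an SN2 opening on a small fragment.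

Key step: step 3

Assumption 1: 13 is taken as a catalogue compound; otherwise it follows from 4-bromo-2-methoxyphenol by ortho-iodination and O-demethylation.
Assumption 2: in step 13 the (S)-biaryl bisphosphine is expected to give the 2S adduct by the facial model that leads from cyclohex-2-enone to (S)-3-arylcyclohexanones; the sense would be checked on 4H-chromen-4-one and phenylboronic acid before 25 is committed.

**Route**

Step 1
Reactants: 1 4-oxo-4H-pyran-2-carboxylic acid (comanic acid)
Product: 3 2-(2-diazoacetyl)-4H-pyran-4-one, via acid chloride 2 (not isolated)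
Conditions: (COCl)2 (1.3 equiv), DMF (cat.), CH2Cl2, 0 °C to rt; evaporate; Me3SiCHN2 (2.0 equiv), Et3N (1.1 equiv), THF/MeCN 1:1, 0 °C to rt; aq NaHCO3
Reagents that add atoms: (trimethylsilyl)diazomethane, C[Si](C)(C)C=[N+]=[N-]
Why: Acid chloride formation followed by C-acylation of the diazoalkane (first half of an Arndt–Eistert sequence); the acid chloride has no α-hydrogen, so no ketene side path exists, and no stereocentre is formed.

Step 2
Reactants: 4 methyl 4-methylpent-3-enoate
Product: 6 triisopropyl[(5-methylhex-4-en-1-yn-1-yl)oxy]silane, via lithium ynolate 5 (not isolated)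
Conditions: CH2Br2 (2.2 equiv), lithium 2,2,6,6-tetramethylpiperidide (2.1 equiv), THF, −78 °C; 4; LiN(SiMe3)2 (1.2 equiv); n-BuLi (3 equiv), −78 to −20 °C; i-Pr3SiCl (1.5 equiv), −78 °C to rt
Reagents that add atoms: dibromomethane, BrCBr; triisopropylsilyl chloride, CC(C)[Si](Cl)(C(C)C)C(C)C
Why: Kowalski ester homologation, in which LiCHBr2 adds to the ester, bromine–lithium exchange of the dibromo enolate triggers a carbenoid 1,2-shift to ynolate 5, and the bulky silyl chloride traps 5 on oxygen to give the siloxyalkyne; no stereocentre is formed.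

Step 3
Reactants: 3 2-(2-diazoacetyl)-4H-pyran-4-one; 6 triisopropyl[(5-methylhex-4-en-1-yn-1-yl)oxy]silane
Product: 9 5-hydroxy-6-(3-methylbut-2-enyl)-7-(triisopropylsilyloxy)-4H-chromen-4-one, via pyranyl ketene 7 (not isolated), via cyclobutenone 8 (not isolated)
Conditions: 6 (1.5 equiv), ClCH2CH2Cl (0.03 M), hν (350–365 nm, Pyrex), rt until N2 evolution ends; then 80 °C, 3 h
Reagents that add atoms: none
Why: Danheiser benzannulation in its diazo ketone form: light induces the Wolff rearrangement of 3 to ketene 7 (this 1,2-shift makes C8–C8a), 7 and the electron-rich alkyne 6 combine in a regiospecific [2+2] cycloaddition to cyclobutenone 8 (C5–C6 and C7–C8), and heating opens 8 (4π) to a dienylketene that closes onto C3 of the pyranone (C4a–C5) and tautomerises to the phenol. The closest known reaction type is the benzannulation of aryl and heteroaryl α-diazo ketones with triisopropylsiloxy alkynes to fused resorcinol monosilyl ethers. Ring A is closed by a thermal 6π-electrocyclisation of the dienylketene, while ring C is not formed here but carried through intact from 1. No stereocentre is formed. The step needs complete regiocontrol, and the substrates secure it: the nucleophilic alkyne carbon, which bears the prenyl group, bonds to the ketene carbonyl carbon (the future C5), and C2 of the pyranone has only one carbon neighbour (C3) for the electrocyclisation, so the prenyl group must end at C6 between the C5 hydroxyl and the C7 silyl ether. Chemoselectivity should follow from the much higher reactivity of the ketene towards the siloxyalkyne than towards the trisubstituted prenyl alkene, and from irradiation at a wavelength that addresses the diazo ketone and not the pyranone.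

Step 4
Reactants: 9 5-hydroxy-6-(3-methylbut-2-enyl)-7-(triisopropylsilyloxy)-4H-chromen-4-one
Product: 10 5-(tert-butyldimethylsilyloxy)-6-(3-methylbut-2-enyl)-7-(triisopropylsilyloxy)-4H-chromen-4-one
Conditions: t-BuMe2SiOTf (1.5 equiv), 2,6-lutidine (3 equiv), CH2Cl2, −40 to 0 °C
Reagents that add atoms: tert-butyldimethylsilyl trifluoromethanesulfonate, CC(C)(C)[Si](C)(C)OS(=O)(=O)C(F)(F)F
Why: Silyl ether formation with the reactive silyl triflate, needed because the hydrogen-bonded C5 hydroxyl would otherwise bind rhodium as a keto-phenolate chelate in step 13; lutidine buffers triflic acid so that the prenyl group is not protonated.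

Step 5
Reactants: 11 (2E)-3-methylpent-2-en-4-yn-1-ol
Product: 12 (2E)-3-methylpenta-2,4-dien-1-ol
Conditions: H2 (1 atm), Pd/CaCO3 poisoned with Pb(OAc)2 (5 wt %), quinoline, Et2O, 0 °C, stopped at 1 equiv H2
Reagents that add atoms: none
Why: Partial hydrogenation of the terminal alkyne over poisoned palladium gives the vinyl group, and the trisubstituted (E)-alkene is not touched.

Step 6
Reactants: 13 5-bromo-3-iodobenzene-1,2-diol
Product: 14 5-bromo-1,2-bis(tert-butyldimethylsilyloxy)-3-iodobenzene
Conditions: t-BuMe2SiCl (2.4 equiv), imidazole (5 equiv), DMF, 0 °C to rt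
Reagents that add atoms: tert-butyldimethylsilyl chloride, CC(C)(C)[Si](C)(C)Cl
Why: Silyl ether formation masks both phenols, which would otherwise bind the borane in step 7 and poison the titanium tartrate catalyst in step 8.

Step 7
Reactants: 12 (2E)-3-methylpenta-2,4-dien-1-ol; 14 5-bromo-1,2-bis(tert-butyldimethylsilyloxy)-3-iodobenzene
Product: 16 (2E)-5-[5-bromo-2,3-bis(tert-butyldimethylsilyloxy)phenyl]-3-methylpent-2-en-1-ol, via bis-boron adduct 15 (not isolated)
Conditions: 12 (1.1 equiv), 9-BBN (2.3 equiv B–H), THF, 0 °C to rt; then 14, PdCl2(dppf) (3 mol %), K3PO4 (3 equiv, 3 M aq, degassed), THF, rt to 40 °C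
Reagents that add atoms: none
Why: Hydroboration/B-alkyl Suzuki–Miyaura coupling, in which 9-BBN adds only to the terminal vinyl carbon and the alkylborane couples at the C–I bond, which undergoes oxidative addition far faster than the C–Br bond; the (E)-alkene geometry is retained.

Step 8
Reactants: 16 (2E)-5-[5-bromo-2,3-bis(tert-butyldimethylsilyloxy)phenyl]-3-methylpent-2-en-1-ol
Product: 17 [(2R,3R)-3-{2-[5-bromo-2,3-bis(tert-butyldimethylsilyloxy)phenyl]ethyl}-3-methyloxiran-2-yl]methanol
Conditions: Ti(OiPr)4 (10 mol %), D-(−)-diethyl tartrate (12 mol %), t-BuOOH (2 equiv, in decane), 4 Å MS, CH2Cl2, −20 °C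
Reagents that add atoms: tert-butyl hydroperoxide, CC(C)(C)OO
Why: Sharpless asymmetric epoxidation, in which the titanium D-(−)-tartrate complex delivers oxygen to the face of the (E)-allylic alcohol that gives the (2R,3R)-epoxy alcohol (reagent control), fixing the carbon that becomes the quaternary chroman centre.

Step 9
Reactants: 17 [(2R,3R)-3-{2-[5-bromo-2,3-bis(tert-butyldimethylsilyloxy)phenyl]ethyl}-3-methyloxiran-2-yl]methanol
Product: 19 (1R)-1-[(2S)-6-bromo-8-hydroxy-2-methylchroman-2-yl]ethane-1,2-diol, via catechol epoxy alcohol 18 (not isolated)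
Conditions: n-Bu4NF (2.2 equiv), AcOH (2.5 equiv), THF, 0 °C; then crude 18, camphorsulfonic acid (5 mol %), CH2Cl2, −20 to 0 °C
Reagents that add atoms: none
Why: Buffered fluoride desilylation followed by acid-catalysed 6-exo intramolecular epoxide opening, in which the phenol ortho to the chain attacks the tertiary epoxide carbon with inversion (SN2-type, stereospecific), so the 3R epoxide carbon becomes the 2S chroman centre; the second phenol is meta to the chain and cannot reach the epoxide.

Step 10
Reactants: 19 (1R)-1-[(2S)-6-bromo-8-hydroxy-2-methylchroman-2-yl]ethane-1,2-diol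
Product: 20 (2S)-6-bromo-8-hydroxy-2-methylchroman-2-carbaldehyde
Conditions: NaIO4 (1.15 equiv), THF/pH 7 phosphate buffer, 0 °C, 20 min
Reagents that add atoms: none
Why: Periodate glycol cleavage (Malaprade reaction) removes the terminal carbon as formaldehyde and gives the non-enolisable α-quaternary aldehyde, so the stereocentre cannot epimerise; the short cold reaction should spare the phenol.

Step 11
Reactants: 20 (2S)-6-bromo-8-hydroxy-2-methylchroman-2-carbaldehyde; 21 diethyl (3-methylbut-2-en-1-yl)phosphonate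
Product: 23 (2S)-6-bromo-8-(tert-butyldimethylsilyloxy)-2-methyl-2-[(1E)-4-methylpenta-1,3-dien-1-yl]chroman, via dienyl phenol 22 (not isolated)
Conditions: 21 (2.4 equiv), n-BuLi (2.3 equiv), THF/DMPU 4:1, −78 °C; 20; −78 to 20 °C; then t-BuMe2SiCl (1.5 equiv), 0 °C to rt
Reagents that add atoms: tert-butyldimethylsilyl chloride, CC(C)(C)[Si](C)(C)Cl
Why: Horner–Wadsworth–Emmons olefination with the lithiated allylic phosphonate, which attacks through its α-carbon and should give the (E)-alkene after equilibration and elimination of the adduct; the lithium phenoxide present in the flask is then silylated.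

Step 12
Reactants: 23 (2S)-6-bromo-8-(tert-butyldimethylsilyloxy)-2-methyl-2-[(1E)-4-methylpenta-1,3-dien-1-yl]chroman
Product: 25 {(2S)-8-(tert-butyldimethylsilyloxy)-2-methyl-2-[(1E)-4-methylpenta-1,3-dien-1-yl]chroman-6-yl}boronic acid, via lithium arylborate 24 (not isolated)
Conditions: B(OiPr)3 (1.5 equiv), THF/toluene, −78 °C; n-BuLi (1.15 equiv) added slowly; −78 to −20 °C; aq NH4Cl (pH 6); used crude
Reagents that add atoms: triisopropyl borate, CC(C)OB(OC(C)C)OC(C)C; water, O
Why: Bromine–lithium exchange with in situ borate trapping and hydrolysis, chosen over a borylation with zerovalent palladium, which could ionise the tertiary dienylic aryl ether; the stereocentre and the diene are not involved.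

Step 13
Reactants: 10 5-(tert-butyldimethylsilyloxy)-6-(3-methylbut-2-enyl)-7-(triisopropylsilyloxy)-4H-chromen-4-one; 25 {(2S)-8-(tert-butyldimethylsilyloxy)-2-methyl-2-[(1E)-4-methylpenta-1,3-dien-1-yl]chroman-6-yl}boronic acid
Product: 26 (2S)-5-(tert-butyldimethylsilyloxy)-2-{(2S)-8-(tert-butyldimethylsilyloxy)-2-methyl-2-[(1E)-4-methylpenta-1,3-dien-1-yl]chroman-6-yl}-6-(3-methylbut-2-enyl)-7-(triisopropylsilyloxy)chroman-4-one
Conditions: 10 (1.3 equiv), 25 (1.0 equiv), [RhCl(C2H4)2]2 (2.5 mol %), (S)-6,6′-dimethoxy-2,2′-bis[bis(3,4,5-trifluorophenyl)phosphino]biphenyl (5.5 mol %), aq KOH (10 mol %), toluene/H2O 10:1, 30 °C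
Reagents that add atoms: none
Why: Rhodium-catalysed enantioselective 1,4-addition of an arylboronic acid to a chromone (Hayashi–Miyaura reaction), in which the aryl–rhodium species formed by transmetalation inserts the C2=C3 bond on the face left open by the (S)-bisphosphine, so C2 is set as S by catalyst control with no influence expected from the remote chroman centre, and hydrolysis of the oxa-π-allyl rhodium releases the flavanone without a chalcone being formed; the prenyl alkene, the diene and the silyl ethers should not react under these near-neutral conditions.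

Step 14
Reactants: 26 (2S)-5-(tert-butyldimethylsilyloxy)-2-{(2S)-8-(tert-butyldimethylsilyloxy)-2-methyl-2-[(1E)-4-methylpenta-1,3-dien-1-yl]chroman-6-yl}-6-(3-methylbut-2-enyl)-7-(triisopropylsilyloxy)chroman-4-one
Product: 27 (2S)-5,7-dihydroxy-2-{(2S)-8-hydroxy-2-methyl-2-[(1E)-4-methylpenta-1,3-dien-1-yl]chroman-6-yl}-6-(3-methylbut-2-enyl)chroman-4-one (CNP0294970.1)
Conditions: n-Bu4NF (4 equiv), AcOH (4.5 equiv), THF, 0 °C to rt
Reagents that add atoms: none
Why: Fluoride cleavage of the three aryl silyl ethers in an acetic acid buffer, so that neither retro-oxa-Michael opening at C2 nor ionisation of the tertiary dienylic ether of ring D should occur and both stereocentres are kept.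

**Compound list**

1 | 4-oxo-4H-pyran-2-carboxylic acid (comanic acid) | OC(=O)c1cc(=O)cco1 | starting material
2 | 4-oxo-4H-pyran-2-carbonyl chloride | O=C(Cl)c1cc(=O)cco1 | intermediate
3 | 2-(2-diazoacetyl)-4H-pyran-4-one | [N-]=[N+]=CC(=O)c1cc(=O)cco1 | intermediate
4 | methyl 4-methylpent-3-enoate | COC(=O)CC=C(C)C | starting material
5 | lithium 5-methylhex-4-en-1-yn-1-olate | [Li+].[O-]C#CCC=C(C)C | intermediate
6 | triisopropyl[(5-methylhex-4-en-1-yn-1-yl)oxy]silane | CC(C)=CCC#CO[Si](C(C)C)(C(C)C)C(C)C | intermediate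
7 | 2-(2-oxoethenyl)-4H-pyran-4-one (pyranyl ketene) | O=C=Cc1cc(=O)cco1 | intermediate
8 | racemic 2-(3-methylbut-2-enyl)-4-(4-oxo-4H-pyran-2-yl)-3-(triisopropylsilyloxy)cyclobut-2-en-1-one | O=C1C(CC=C(C)C)=C(O[Si](C(C)C)(C(C)C)C(C)C)C1c1cc(=O)cco1 | intermediate
9 | 5-hydroxy-6-(3-methylbut-2-enyl)-7-(triisopropylsilyloxy)-4H-chromen-4-one | O=c1ccoc2cc(O[Si](C(C)C)(C(C)C)C(C)C)c(CC=C(C)C)c(O)c12 | intermediate
10 | 5-(tert-butyldimethylsilyloxy)-6-(3-methylbut-2-enyl)-7-(triisopropylsilyloxy)-4H-chromen-4-one | O=c1ccoc2cc(O[Si](C(C)C)(C(C)C)C(C)C)c(CC=C(C)C)c(O[Si](C)(C)C(C)(C)C)c12 | intermediate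
11 | (2E)-3-methylpent-2-en-4-yn-1-ol | C#C/C(C)=C/CO | starting material
12 | (2E)-3-methylpenta-2,4-dien-1-ol | C=C/C(C)=C/CO | intermediate
13 | 5-bromo-3-iodobenzene-1,2-diol | Oc1cc(Br)cc(I)c1O | starting material
14 | 5-bromo-1,2-bis(tert-butyldimethylsilyloxy)-3-iodobenzene | CC(C)(C)[Si](C)(C)Oc1cc(Br)cc(I)c1O[Si](C)(C)C(C)(C)C | intermediate
15 | 9-{(3E)-5-[(9-borabicyclo[3.3.1]nonan-9-yl)oxy]-3-methylpent-3-en-1-yl}-9-borabicyclo[3.3.1]nonane | B1(CC/C(C)=C/COB2C3CCCC2CCC3)C2CCCC1CCC2 | intermediate
16 | (2E)-5-[5-bromo-2,3-bis(tert-butyldimethylsilyloxy)phenyl]-3-methylpent-2-en-1-ol | OC/C=C(C)/CCc1cc(Br)cc(O[Si](C)(C)C(C)(C)C)c1O[Si](C)(C)C(C)(C)C | intermediate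
17 | [(2R,3R)-3-{2-[5-bromo-2,3-bis(tert-butyldimethylsilyloxy)phenyl]ethyl}-3-methyloxiran-2-yl]methanol | OC[C@H]1O[C@]1(C)CCc1cc(Br)cc(O[Si](C)(C)C(C)(C)C)c1O[Si](C)(C)C(C)(C)C | intermediate
18 | 5-bromo-3-{2-[(2R,3R)-3-(hydroxymethyl)-2-methyloxiran-2-yl]ethyl}benzene-1,2-diol | OC[C@H]1O[C@]1(C)CCc1cc(Br)cc(O)c1O | intermediate
19 | (1R)-1-[(2S)-6-bromo-8-hydroxy-2-methylchroman-2-yl]ethane-1,2-diol | OC[C@@H](O)[C@]1(C)CCc2cc(Br)cc(O)c2O1 | intermediate
20 | (2S)-6-bromo-8-hydroxy-2-methylchroman-2-carbaldehyde | O=C[C@]1(C)CCc2cc(Br)cc(O)c2O1 | intermediate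
21 | diethyl (3-methylbut-2-en-1-yl)phosphonate | CCOP(=O)(CC=C(C)C)OCC | starting material
22 | (2S)-6-bromo-2-methyl-2-[(1E)-4-methylpenta-1,3-dien-1-yl]chroman-8-ol | CC(C)=C/C=C/[C@]1(C)CCc2cc(Br)cc(O)c2O1 | intermediate
23 | (2S)-6-bromo-8-(tert-butyldimethylsilyloxy)-2-methyl-2-[(1E)-4-methylpenta-1,3-dien-1-yl]chroman | CC(C)=C/C=C/[C@]1(C)CCc2cc(Br)cc(O[Si](C)(C)C(C)(C)C)c2O1 | intermediate
24 | lithium {(2S)-8-(tert-butyldimethylsilyloxy)-2-methyl-2-[(1E)-4-methylpenta-1,3-dien-1-yl]chroman-6-yl}tri(propan-2-yloxy)borate | [Li+].CC(C)=C/C=C/[C@]1(C)CCc2cc([B-](OC(C)C)(OC(C)C)OC(C)C)cc(O[Si](C)(C)C(C)(C)C)c2O1 | intermediate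
25 | {(2S)-8-(tert-butyldimethylsilyloxy)-2-methyl-2-[(1E)-4-methylpenta-1,3-dien-1-yl]chroman-6-yl}boronic acid | CC(C)=C/C=C/[C@]1(C)CCc2cc(B(O)O)cc(O[Si](C)(C)C(C)(C)C)c2O1 | intermediate
26 | (2S)-5-(tert-butyldimethylsilyloxy)-2-{(2S)-8-(tert-butyldimethylsilyloxy)-2-methyl-2-[(1E)-4-methylpenta-1,3-dien-1-yl]chroman-6-yl}-6-(3-methylbut-2-enyl)-7-(triisopropylsilyloxy)chroman-4-one | CC(C)=C/C=C/[C@]1(C)CCc2cc([C@@H]3CC(=O)c4c(cc(O[Si](C(C)C)(C(C)C)C(C)C)c(CC=C(C)C)c4O[Si](C)(C)C(C)(C)C)O3)cc(O[Si](C)(C)C(C)(C)C)c2O1 | intermediate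
27 | (2S)-5,7-dihydroxy-2-{(2S)-8-hydroxy-2-methyl-2-[(1E)-4-methylpenta-1,3-dien-1-yl]chroman-6-yl}-6-(3-methylbut-2-enyl)chroman-4-one (CNP0294970.1) | CC(C)=C/C=C/[C@]1(C)CCc2cc([C@@H]3CC(=O)c4c(cc(O)c(CC=C(C)C)c4O)O3)cc(O)c2O1 | target

**Count and risks**

Total step count: 14. Longest linear sequence: 9 steps (13 → 14 → 16 → 17 → 19 → 20 → 23 → 25 → 26 → 27; the branch from 11 is equally long).

The three steps most likely to fail:

1. Step 3 (benzannulation). The pyranone chromophore may compete for light, the ketene may dimerise before it meets the alkyne, or the electrocyclisation may stall at the cyclobutenone. The fallback takes ring A from an arene instead of building it. It does not set out from a numbered compound: compounds 1 to 8 are replaced by purchased 5,7-dihydroxy-4H-chromen-4-one F1. F1 would be silylated at the non-chelated 7-hydroxyl (i-Pr3SiCl, imidazole, DMF) to 5-hydroxy-7-(triisopropylsilyloxy)-4H-chromen-4-one F2. F2 would be iodinated ortho to the hydrogen-bonded 5-hydroxyl (N-iodosuccinimide, DMF, rt) to 5-hydroxy-6-iodo-7-(triisopropylsilyloxy)-4H-chromen-4-one F3. F3 would be prenylated by Stille coupling with tributyl(3-methylbut-2-enyl)stannane [Pd(PPh3)4, LiCl, DMF, 80 °C]. The fallback comes back to the route at 9.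

2. Step 13 (fragment union). Protodeboronation of the electron-rich boronic acid may outrun insertion into the hindered chromone, or facial selectivity at C2 may be poor. The fallback sets out from 10 and 25 and forms the C2–aryl bond without a stereocentre. An oxidative Heck-type C2 arylation (Pd(OCOCF3)2, 2,2′-bipyridine, O2, DMSO; divalent palladium throughout) would give the flavone 5-(tert-butyldimethylsilyloxy)-2-{(2S)-8-(tert-butyldimethylsilyloxy)-2-methyl-2-[(1E)-4-methylpenta-1,3-dien-1-yl]chroman-6-yl}-6-(3-methylbut-2-enyl)-7-(triisopropylsilyloxy)-4H-chromen-4-one F4. C2 would then be set by hydride delivery in a copper hydride 1,4-reduction [Cu(OAc)2, (S)-DTBM-SEGPHOS, (EtO)2MeSiH, t-BuOH, toluene, 0 °C]. The fallback comes back to the route at 26.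

3. Step 9 (epoxide-opening ring closure). Partial ionisation at the tertiary epoxide carbon would erode the configuration, and hydride shift to a ketone may compete with the 6-exo attack. The fallback sets out from 16 and sets the quaternary centre by asymmetric allylic etherification instead.
   - 16 would be converted (ClCO2Me, pyridine, CH2Cl2, 0 °C) to (2E)-5-[5-bromo-2,3-bis(tert-butyldimethylsilyloxy)phenyl]-3-methylpent-2-en-1-yl methyl carbonate F5.
   - F5 would be desilylated (n-Bu4NF, AcOH, THF) to (2E)-5-(5-bromo-2,3-dihydroxyphenyl)-3-methylpent-2-en-1-yl methyl carbonate F6.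
   - F6 would be cyclised by a Tsuji–Trost reaction with zerovalent palladium [Pd2(dba)3·CHCl3 (2 mol %), N,N′-(cyclohexane-1,2-diyl)bis[2-(diphenylphosphino)benzamide] (6 mol %, the enantiomer that gives the 2S product), AcOH (1 equiv), CH2Cl2, rt] to (2S)-6-bromo-2-methyl-2-vinylchroman-8-ol F7.
   - F7 would be cleaved by Lemieux–Johnson oxidation (OsO4 (2 mol %), NaIO4, 2,6-lutidine, dioxane/H2O).
   
   The fallback comes back to the route at 20.

Further compounds
F1 | step 3 | 5,7-dihydroxy-4H-chromen-4-one | O=c1ccoc2cc(O)cc(O)c12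
F2 | step 3 | 5-hydroxy-7-(triisopropylsilyloxy)-4H-chromen-4-one | O=c1ccoc2cc(O[Si](C(C)C)(C(C)C)C(C)C)cc(O)c12
F3 | step 3 | 5-hydroxy-6-iodo-7-(triisopropylsilyloxy)-4H-chromen-4-one | O=c1ccoc2cc(O[Si](C(C)C)(C(C)C)C(C)C)c(I)c(O)c12
F4 | step 13 | 5-(tert-butyldimethylsilyloxy)-2-{(2S)-8-(tert-butyldimethylsilyloxy)-2-methyl-2-[(1E)-4-methylpenta-1,3-dien-1-yl]chroman-6-yl}-6-(3-methylbut-2-enyl)-7-(triisopropylsilyloxy)-4H-chromen-4-one | CC(C)=C/C=C/[C@]1(C)CCc2cc(-c3cc(=O)c4c(cc(O[Si](C(C)C)(C(C)C)C(C)C)c(CC=C(C)C)c4O[Si](C)(C)C(C)(C)C)o3)cc(O[Si](C)(C)C(C)(C)C)c2O1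
F5 | step 9 | (2E)-5-[5-bromo-2,3-bis(tert-butyldimethylsilyloxy)phenyl]-3-methylpent-2-en-1-yl methyl carbonate | COC(=O)OC/C=C(C)/CCc1cc(Br)cc(O[Si](C)(C)C(C)(C)C)c1O[Si](C)(C)C(C)(C)C
F6 | step 9 | (2E)-5-(5-bromo-2,3-dihydroxyphenyl)-3-methylpent-2-en-1-yl methyl carbonate | COC(=O)OC/C=C(C)/CCc1cc(Br)cc(O)c1O
F7 | step 9 | (2S)-6-bromo-2-methyl-2-vinylchroman-8-ol | C=C[C@]1(C)CCc2cc(Br)cc(O)c2O1
A1 | direct plan | 1-[6-hydroxy-3-(3-methylbut-2-enyl)-2,4-bis(tert-butyldimethylsilyloxy)phenyl]ethanone | CC(=O)c1c(O)cc(O[Si](C)(C)C(C)(C)C)c(CC=C(C)C)c1O[Si](C)(C)C(C)(C)C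
A2 | direct plan | 3-[(3E)-3,7-dimethylocta-3,6-dienyl]-4,5-bis(triethylsilyloxy)benzaldehyde | CC(C)=CC/C=C(C)/CCc1cc(C=O)cc(O[Si](CC)(CC)CC)c1O[Si](CC)(CC)CC
A3 | direct plan | (E)-1-[6-hydroxy-3-(3-methylbut-2-enyl)-2,4-bis(tert-butyldimethylsilyloxy)phenyl]-3-{3-[(3E)-3,7-dimethylocta-3,6-dienyl]-4,5-bis(triethylsilyloxy)phenyl}prop-2-en-1-one | CC(C)=CC/C=C(C)/CCc1cc(/C=C/C(=O)c2c(O)cc(O[Si](C)(C)C(C)(C)C)c(CC=C(C)C)c2O[Si](C)(C)C(C)(C)C)cc(O[Si](CC)(CC)CC)c1O[Si](CC)(CC)CC
A4 | direct plan | (2S)-2-{3-[(3E)-3,7-dimethylocta-3,6-dienyl]-4,5-dihydroxyphenyl}-5,7-bis(tert-butyldimethylsilyloxy)-6-(3-methylbut-2-enyl)chroman-4-one | CC(C)=CC/C=C(C)/CCc2cc([C@@H]3CC(=O)c4c(cc(O[Si](C)(C)C(C)(C)C)c(CC=C(C)C)c4O[Si](C)(C)C(C)(C)C)O3)cc(O)c2O
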